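Ring A is drawn from a cycloheptanone in which the future ester carbon C19 is a ring member between C4 and C5. That carbonyl works three times before it leaves the ring: CBS reduction makes it the only source of absolute configuration; its silyl ether steers a Diels–Alder reaction that builds ring B with the C10 quaternary methyl, C8 methylene and C9 carbon; as an enone it admits the 6α oxygen. Photochemical Wolff rearrangement of the derived α-diazo ketone then contracts the seven-membered ring to ring A, forming C4–C5 and turning C19 into the ester; methylation of the C4 enolate anti to the C10 methyl and a late Negishi coupling with the (Z)-dienyl iodide finish the route.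

Key step: step 13

Remark: labdane numbering is used for every compound (in 1–18 the ring carbon between C4 and C5 is the future C19), and 3-methylcyclohept-2-en-1-one (1) is taken as a catalogue compound.

Step 1
Reactants: 1 3-methylcyclohept-2-en-1-one
Product: 2 2-iodo-3-methylcyclohept-2-en-1-one
Conditions: I2, pyridine, CH2Cl2, rt, dark
Reagents that add atoms: iodine II
Why: α-Iodination of the enone by conjugate addition of pyridine, iodination of the enolate and loss of pyridine should give the alkenyl iodide that serves both the asymmetric reduction and the later coupling.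

Step 2
Reactants: 2 2-iodo-3-methylcyclohept-2-en-1-one
Product: 3 (1S)-2-iodo-3-methylcyclohept-2-en-1-ol
Conditions: (R)-2-methyl-CBS-oxazaborolidine (20 mol%), BH3·SMe2, THF, −20 °C
Reagents that add atoms: none
Why: Corey–Bakshi–Shibata reduction in which the iodoalkenyl carbon is the large group, so the (R)-catalyst should deliver hydride to give the (1S)-alcohol and thereby fix C19 (oxygen on the β face).

Step 3
Reactants: 3 (1S)-2-iodo-3-methylcyclohept-2-en-1-ol
Product: 4 tert-butyl{[(1S)-2-iodo-3-methylcyclohept-2-en-1-yl]oxy}dimethylsilane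
Conditions: TBSCl, imidazole, DMF, rt
Reagents that add atoms: tert-butyldimethylsilyl chloride CC(C)(C)[Si](C)(C)Cl
Why: Silylation of the secondary alcohol gives the bulky OTBS group that later shields one face of the diene.

Step 4
Reactants: 4 tert-butyl{[(1S)-2-iodo-3-methylcyclohept-2-en-1-yl]oxy}dimethylsilane
Product: 5 tert-butyl{[(1S)-2-ethenyl-3-methylcyclohept-2-en-1-yl]oxy}dimethylsilane
Conditions: tributyl(ethenyl)stannane, Pd(PPh3)4 (5 mol%), CuI (10 mol%), DMF, 60 °C
Reagents that add atoms: tributyl(ethenyl)stannane C=C[Sn](CCCC)(CCCC)CCCC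
Why: Stille coupling at the hindered alkenyl iodide, accelerated by CuI, should install C6 and C7 as the vinyl group and complete the diene C10=C5–C6=C7.

Step 5
Reactants: 5 tert-butyl{[(1S)-2-ethenyl-3-methylcyclohept-2-en-1-yl]oxy}dimethylsilane; 6 ethyl buta-2,3-dienoate
Product: 7 Diels–Alder ester (19β-OTBS; 10β-Me; Δ5; 8(17)-ene; both C9 epimers)
Conditions: 6 (3 equiv), BHT (cat.), toluene, 110 °C, sealed tube
Reagents that add atoms: none
Why: Thermal Diels–Alder reaction in which the unsubstituted diene terminus C7 bonds to the electrophilic central allene carbon (C8) and C9 bonds to C10 (ortho orientation), while the allenoate approaches the face opposite the pseudoaxial OTBS on C19, which should set the C10 methyl β; C9 forms as a mixture that step 6 corrects.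

Step 6
Reactants: 7 Diels–Alder ester (C9 epimers)
Product: 9 9β-ethyl ester (9α-H), via lithium dienolate 8 (not isolated)
Conditions: LiN(iPr)2, THF, −78 °C; then AcOH, THF, −78 °C
Reagents that add atoms: none
Why: Deprotonation at C9 gives one extended enolate from both epimers, and kinetic α-protonation of this dienolate from the α face, away from the axial C10 methyl, should give the equatorial 9β-ester with the 8(17)-alkene kept.

Step 7
Reactants: 9 9β-ethyl ester
Product: 10 primary alcohol (C11–OH; 19β-OTBS)
Conditions: iBu2AlH (3 equiv), CH2Cl2, −78 → 0 °C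
Reagents that add atoms: none
Why: Hydride reduction of the ester to the primary alcohol leaves the silyl ether and both alkenes untouched and removes the only acidic C–H of ring B before the base steps.

Step 8
Reactants: 10 primary alcohol
Product: 11 diol (19β-OH; C11–OH)
Conditions: Bu4NF, THF, 40 °C
Reagents that add atoms: none
Why: Fluoride cleavage of the silyl ether frees the allylic C19 alcohol once it has done its work as stereodirecting group.

Step 9
Reactants: 11 diol
Product: 12 hydroxy enone (C19=O conjugated with C5=C6)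
Conditions: MnO2 (20 equiv), CH2Cl2, rt
Reagents that add atoms: none
Why: MnO2 oxidises only the allylic secondary alcohol and leaves the homoallylic primary alcohol, giving the s-cis enone needed for the oxygenation of C6.

Step 10
Reactants: 12 hydroxy enone
Product: 14 keto diol (6α-OH; 5α-H; trans ring fusion), via boryl ketone 13 (not isolated)
Conditions: CuCl (5 mol%), Xantphos (5 mol%), NaOtBu (10 mol%), B2pin2, MeOH, THF, rt; then 30% H2O2, aq NaHCO3, 0 °C
Reagents that add atoms: hydrogen peroxide OO
Why: Copper-catalysed conjugate borylation should add boron to C6 from the α face (the β face is screened by the axial C10 methyl), protonation at C5 anti to that methyl gives the trans fusion (also the more stable epimer at this ketone α-carbon), and oxidation of C–B with retention gives the equatorial 6α-OH.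

Step 11
Reactants: 14 keto diol
Product: 15 bis(triethylsilyl) ether of 14
Conditions: TESOTf, 2,6-lutidine, CH2Cl2, −78 °C
Reagents that add atoms: triethylsilyl trifluoromethanesulfonate CC[Si](CC)(CC)OS(=O)(=O)C(F)(F)F
Why: Silylation of both hydroxyls protects them from the bases of steps 12 and 14 and blocks retro-aldol cleavage and lactone formation.

Step 12
Reactants: 15 bis(triethylsilyl) ether
Product: 18 α-diazo ketone (N2 on C4), via lithium enolate 16 (not isolated), via trifluoroacetyl ketone 17 (not isolated)
Conditions: LiN(SiMe3)2, THF, −78 °C; CF3CO2CH2CF3; then MsN3, Et3N, H2O, MeCN, rt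
Reagents that add atoms: methanesulfonyl azide CS(=O)(=O)N=[N+]=[N-]
Why: Detrifluoroacetylative diazo transfer: kinetic deprotonation occurs at C4, the only α-carbon with two hydrogens, the enolate is trifluoroacetylated, and the 1,3-dicarbonyl compound takes up N2 from the sulfonyl azide with loss of the trifluoroacetyl group.

Step 13
Reactants: 18 α-diazo ketone
Product: 20 ring-contracted methyl ester (ring A six-membered; C4 epimers), via ketene 19 (not isolated)
Conditions: hν (365 nm), MeOH/THF, rt
Reagents that add atoms: methanol CO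
Why: Direct excitation of the cyclic α-diazo ketone, locked s-cis by the ring, expels N2 with concerted 1,2-shift of C5 from C19 to C4 to give ketene 19, which methanol traps as the ester; this is the photochemical Wolff ring contraction known for cyclic 2-diazo ketones. Ring A is closed not by a cyclisation but by this 1,2-shift, which makes the C4–C5 bond and takes C19 out of the ring (seven- to six-membered). C5 migrates with retention, so the trans fusion set in step 10 is kept; the new centre C4 (H and CO2Me) forms without control, which does not matter because step 14 planarises it. The step needs the diazo group on C4 and not C5, which step 12 secures, and rearrangement in preference to O–H insertion or 1,2-hydride shift, which the enforced s-cis geometry and direct irradiation favour.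

Step 14
Reactants: 20 ring-contracted methyl ester
Product: 22 C4-methylated ester (4α-Me; 4β-CO2Me), via lithium ester enolate 21 (not isolated)
Conditions: LiN(iPr)2, THF/DMPU, −78 °C; MeI, −78 → −20 °C
Reagents that add atoms: iodomethane CI
Why: Alkylation of the exocyclic C4 ester enolate from the α face, the β face being blocked by the 1,3-diaxial C10 methyl, should place methyl equatorial and CO2Me axial, the usual outcome for C4 ester enolates of 10-methyl trans-decalins.

Step 15
Reactants: 22 C4-methylated ester
Product: 23 diol ester (6α-OH; C11–OH)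
Conditions: HF·pyridine, THF/pyridine, 0 °C → rt
Reagents that add atoms: none
Why: Fluoride cleavage removes both triethylsilyl ethers without touching the hindered ester or the exocyclic alkene.

Step 16
Reactants: 23 diol ester
Product: 24 primary iodide (C11–I; 6α-OH)
Conditions: I2, PPh3, imidazole, CH2Cl2, 0 °C
Reagents that add atoms: iodine II
Why: Appel-type iodination should convert only the primary C11 alcohol, because the hindered secondary 6α-OH does not form a displaceable phosphonium species at a useful rate.

Step 17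
Reactants: 24 primary iodide
Product: 25 iodo acetate (6α-OAc)
Conditions: Ac2O, DMAP, pyridine, rt
Reagents that add atoms: acetic anhydride CC(=O)OC(C)=O
Why: DMAP-catalysed acylation of the equatorial 6α-OH installs the acetate of the target.

Step 18
Reactants: 26 prop-2-yn-1-ol
Product: 28 (2Z)-3-iodo-2-methylprop-2-en-1-ol, via alkenylmagnesium alkoxide 27 (not isolated)
Conditions: MeMgBr (2.5 equiv), CuI (10 mol%), Et2O, −10 °C → rt; then I2, −78 °C → rt
Reagents that add atoms: methylmagnesium bromide C[Mg]Br; iodine II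
Why: Copper-catalysed anti carbomagnesiation of the propargylic alkoxide puts methyl on the inner carbon and magnesium on the terminus cis to the CH2O group, and iodinolysis with retention gives the (Z)-iodide.

Step 19
Reactants: 28 (2Z)-3-iodo-2-methylprop-2-en-1-ol
Product: 29 (2Z)-3-iodo-2-methylprop-2-enal
Conditions: MnO2, CH2Cl2, rt, dark
Reagents that add atoms: none
Why: Neutral MnO2 oxidation of the allylic alcohol should keep the alkene geometry.

Step 20
Reactants: 29 (2Z)-3-iodo-2-methylprop-2-enal
Product: 30 (1Z)-1-iodo-2-methylbuta-1,3-diene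
Conditions: Ph3PCH3Br, n-BuLi, THF, 0 °C; then 29, −78 → 0 °C; used as a solution
Reagents that add atoms: methyltriphenylphosphonium bromide C[P+](c1ccccc1)(c1ccccc1)c1ccccc1.[Br-]
Why: Wittig methylenation of the enal builds the terminal vinyl group and does not touch the iodoalkene geometry.

Step 21
Reactants: 25 iodo acetate; 30 (1Z)-1-iodo-2-methylbuta-1,3-diene
Product: 32 methyl (12Z)-6α-acetoxylabda-8(17),12,14-trien-19-oate, via alkylzinc iodide 31 (not isolated)
Conditions: Zn dust (activated with 1,2-dibromoethane and TMSCl), LiCl, THF, 40 °C; then 30, Pd2(dba)3 (2.5 mol%), SPhos (10 mol%), THF, rt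
Reagents that add atoms: none
Why: Negishi coupling: zinc inserts into the primary C11–I bond (ester and acetate are tolerated) and palladium-catalysed sp3–sp2 coupling with the alkenyl iodide forms C11–C12 with retention of the (Z) geometry.

Compound list
1 | 3-methylcyclohept-2-en-1-one | CC1=CC(=O)CCCC1 | starting material
2 | 2-iodo-3-methylcyclohept-2-en-1-one | CC1=C(I)C(=O)CCCC1 | intermediate
3 | (1S)-2-iodo-3-methylcyclohept-2-en-1-ol | CC1=C(I)[C@@H](O)CCCC1 | intermediate
4 | tert-butyl{[(1S)-2-iodo-3-methylcyclohept-2-en-1-yl]oxy}dimethylsilane | CC1=C(I)[C@@H](O[Si](C)(C)C(C)(C)C)CCCC1 | intermediate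
5 | tert-butyl{[(1S)-2-ethenyl-3-methylcyclohept-2-en-1-yl]oxy}dimethylsilane | CC1=C(C=C)[C@@H](O[Si](C)(C)C(C)(C)C)CCCC1 | intermediate
6 | ethyl buta-2,3-dienoate | C=C=CC(=O)OCC | starting material
7 | ethyl 5-(tert-butyldimethylsilyloxy)-9a-methyl-2-methylidene-2,3,5,6,7,8,9,9a-octahydro-1H-benzo[7]annulene-1-carboxylate (19β-OTBS, 10β-Me, Δ5, 8(17)-ene, both C9 epimers) | CCOC(=O)C1C(=C)CC=C2[C@]1(C)CCCC[C@@H]2O[Si](C)(C)C(C)(C)C | intermediate
8 | lithium dienolate of 7 (C9=C11(OEt)OLi) | CCOC(O[Li])=C1C(=C)CC=C2[C@]1(C)CCCC[C@@H]2O[Si](C)(C)C(C)(C)C | intermediate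
9 | single epimer of 7 with 9β-CO2Et and 9α-H | CCOC(=O)[C@H]1C(=C)CC=C2[C@]1(C)CCCC[C@@H]2O[Si](C)(C)C(C)(C)C | intermediate
10 | [5-(tert-butyldimethylsilyloxy)-9a-methyl-2-methylidene-2,3,5,6,7,8,9,9a-octahydro-1H-benzo[7]annulen-1-yl]methanol (C11–OH, 9α-H, 19β-OTBS) | OC[C@H]1C(=C)CC=C2[C@]1(C)CCCC[C@@H]2O[Si](C)(C)C(C)(C)C | intermediate
11 | 1-(hydroxymethyl)-9a-methyl-2-methylidene-2,3,5,6,7,8,9,9a-octahydro-1H-benzo[7]annulen-5-ol (19β-OH) | OC[C@H]1C(=C)CC=C2[C@]1(C)CCCC[C@@H]2O | intermediate
12 | 1-(hydroxymethyl)-9a-methyl-2-methylidene-1,2,3,6,7,8,9,9a-octahydro-5H-benzo[7]annulen-5-one (enone C19(=O)–C5=C6) | OC[C@H]1C(=C)CC=C2[C@]1(C)CCCCC2=O | intermediate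
13 | boryl ketone: 12 with 6α-Bpin and 5α-H | OC[C@H]1C(=C)C[C@H](B3OC(C)(C)C(C)(C)O3)[C@@H]2[C@]1(C)CCCCC2=O | intermediate
14 | 4-hydroxy-1-(hydroxymethyl)-9a-methyl-2-methylidenedecahydro-5H-benzo[7]annulen-5-one (6α-OH, 5α-H, trans-fused, 9α-H, 10β-Me) | OC[C@H]1C(=C)C[C@H](O)[C@@H]2[C@]1(C)CCCCC2=O | intermediate
15 | bis(triethylsilyl) ether of 14 | CC[Si](CC)(CC)OC[C@H]1C(=C)C[C@H](O[Si](CC)(CC)CC)[C@@H]2[C@]1(C)CCCCC2=O | intermediate
16 | lithium enolate of 15 (C4=C19–OLi) | CC[Si](CC)(CC)OC[C@H]1C(=C)C[C@H](O[Si](CC)(CC)CC)[C@@H]2[C@]1(C)CCCC=C2O[Li] | intermediate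
17 | 15 carrying a trifluoroacetyl group on C4 | CC[Si](CC)(CC)OC[C@H]1C(=C)C[C@H](O[Si](CC)(CC)CC)[C@@H]2[C@]1(C)CCCC(C(=O)C(F)(F)F)C2=O | intermediate
18 | α-diazo ketone: 15 with N2 on C4 | CC[Si](CC)(CC)OC[C@H]1C(=C)C[C@H](O[Si](CC)(CC)CC)[C@@H]2[C@]1(C)CCCC(=[N+]=[N-])C2=O | intermediate
19 | ketene (C4=C19=O on the six-membered ring A) | CC[Si](CC)(CC)OC[C@H]1C(=C)C[C@H](O[Si](CC)(CC)CC)[C@@H]2[C@]1(C)CCCC2=C=O | intermediate
20 | methyl 4a-methyl-6-methylidene-8-(triethylsilyloxy)-5-[(triethylsilyloxy)methyl]decahydronaphthalene-1-carboxylate (5α-H, 6α-OTES, 9α-H, 10β-Me, C4 epimers) | CC[Si](CC)(CC)OC[C@H]1C(=C)C[C@H](O[Si](CC)(CC)CC)[C@@H]2[C@]1(C)CCCC2C(=O)OC | intermediate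
21 | lithium enolate of 20 (C4=C19(OMe)OLi) | CC[Si](CC)(CC)OC[C@H]1C(=C)C[C@H](O[Si](CC)(CC)CC)[C@@H]2[C@]1(C)CCCC2=C(OC)O[Li] | intermediate
22 | methyl 1,4a-dimethyl-6-methylidene-8-(triethylsilyloxy)-5-[(triethylsilyloxy)methyl]decahydronaphthalene-1-carboxylate (4α-Me, 4β-CO2Me) | CC[Si](CC)(CC)OC[C@H]1C(=C)C[C@H](O[Si](CC)(CC)CC)[C@@H]2[C@]1(C)CCC[C@]2(C)C(=O)OC | intermediate
23 | methyl 8-hydroxy-5-(hydroxymethyl)-1,4a-dimethyl-6-methylidenedecahydronaphthalene-1-carboxylate (6α-OH, C11–OH) | OC[C@H]1C(=C)C[C@H](O)[C@@H]2[C@]1(C)CCC[C@]2(C)C(=O)OC | intermediate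
24 | methyl 8-hydroxy-5-(iodomethyl)-1,4a-dimethyl-6-methylidenedecahydronaphthalene-1-carboxylate | IC[C@H]1C(=C)C[C@H](O)[C@@H]2[C@]1(C)CCC[C@]2(C)C(=O)OC | intermediate
25 | methyl 8-acetoxy-5-(iodomethyl)-1,4a-dimethyl-6-methylidenedecahydronaphthalene-1-carboxylate (6α-OAc) | IC[C@H]1C(=C)C[C@H](OC(C)=O)[C@@H]2[C@]1(C)CCC[C@]2(C)C(=O)OC | intermediate
26 | prop-2-yn-1-ol | C#CCO | starting material
27 | (Z)-alkenylmagnesium alkoxide from carbomagnesiation of 26 | Br[Mg]OC/C(C)=C\[Mg]Br | intermediate
28 | (2Z)-3-iodo-2-methylprop-2-en-1-ol | OC/C(C)=C\I | intermediate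
29 | (2Z)-3-iodo-2-methylprop-2-enal | O=C/C(C)=C\I | intermediate
30 | (1Z)-1-iodo-2-methylbuta-1,3-diene | C=C/C(C)=C\I | intermediate
31 | alkylzinc iodide from 25 (C11–ZnI) | I[Zn]C[C@H]1C(=C)C[C@H](OC(C)=O)[C@@H]2[C@]1(C)CCC[C@]2(C)C(=O)OC | intermediate
32 | methyl (12Z)-6α-acetoxylabda-8(17),12,14-trien-19-oate (methyl 8-acetoxy-1,4a-dimethyl-6-methylidene-5-[(2Z)-3-methylpenta-2,4-dien-1-yl]decahydronaphthalene-1-carboxylate) | C=C/C(C)=C\C[C@H]1C(=C)C[C@H](OC(C)=O)[C@@H]2[C@]1(C)CCC[C@]2(C)C(=O)OC | target

Total step count: 21 steps.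
Longest linear sequence: 18 steps (steps 1–17, then step 21); steps 18–20 make the side-chain fragment.

Steps most likely to fail

Step 5. The cycloaddition joins a tetrasubstituted diene terminus to an allenoate; it may be too slow, so that allenoate oligomerisation or a 1,5-hydrogen shift of the diene takes over, or it may lose regio- or facial control. The fallback sets out from 5 and uses dimethyl acetylenedicarboxylate, a stronger and symmetric dienophile that removes the regiochemical question, to give the diene diester F1 by approach anti to the OTBS group. iBu2AlH at −78 °C should reduce the less hindered C8 ester (the C9 ester is shielded by the C10 quaternary centre) to the allylic alcohol F2. Formylation with formic acetic anhydride and pyridine gives the allylic formate F3. Formate reduction of the Tsuji–Trost type with Pd(OAc)2 and PBu3 should deliver hydride to the more substituted allyl terminus C9 from the palladium-bearing α face, giving the 8(17)-ene methyl ester F4 with 9α-H. iBu2AlH reduction of F4 comes back to the route at 10.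

Step 13. The photogenerated species may leave the Wolff path by O–H insertion into methanol or by 1,2-hydride shift to an enone, or irradiation may degrade the silyl ethers. The fallback sets out from 15 and contracts the ring by a silver-assisted semibenzilic (quasi-Favorskii) shift instead. LiN(SiMe3)2 and TMSCl give the trimethylsilyl enol ether F6 on the C4 side, and NBS converts it into the α-bromo ketone F7. AgSbF6 in methanol should then add methanol to the carbonyl and pull off bromide while C5 shifts from C19 to C4, which returns to the route at 20.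

Step 10. Boron may add from the wrong face, C5 may be protonated to the cis-fused ketone, or the β-hydroxy ketone may eliminate or undergo retro-aldol cleavage under the basic oxidation. The fallback sets out from 12: Weitz–Scheffer epoxidation (H2O2, NaOH, MeOH, 0 °C) should add hydroperoxide to C6 from the α face and give the 5α,6α-epoxy ketone F5. SmI2 in THF/MeOH at −78 °C cleaves the C5–O bond next to the ketone, and protonation of the samarium enolate gives the 6α-hydroxy ketone, returning to the route at 14.

Further compounds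
F1 | step 5 | dimethyl 5-(tert-butyldimethylsilyloxy)-9a-methyl-5,6,7,8,9,9a-hexahydro-3H-benzo[7]annulene-1,2-dicarboxylate (Δ5, Δ8, 19β-OTBS, 10β-Me) | COC(=O)C1=C(C(=O)OC)CC=C2[C@]1(C)CCCC[C@@H]2O[Si](C)(C)C(C)(C)C
F2 | step 5 | F1 with the C8 ester reduced to CH2OH | COC(=O)C1=C(CO)CC=C2[C@]1(C)CCCC[C@@H]2O[Si](C)(C)C(C)(C)C
F3 | step 5 | formate ester of F2 | COC(=O)C1=C(COC=O)CC=C2[C@]1(C)CCCC[C@@H]2O[Si](C)(C)C(C)(C)C
F4 | step 5 | methyl ester analogue of 9 (9β-CO2Me, 9α-H, 8(17)-ene) | COC(=O)[C@H]1C(=C)CC=C2[C@]1(C)CCCC[C@@H]2O[Si](C)(C)C(C)(C)C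
F5 | step 10 | 5α,6α-epoxide of 12 | OC[C@H]1C(=C)C[C@@H]2O[C@]23[C@]1(C)CCCCC3=O
F6 | step 13 | trimethylsilyl enol ether of 15 (C4=C19–OTMS) | CC[Si](CC)(CC)OC[C@H]1C(=C)C[C@H](O[Si](CC)(CC)CC)[C@@H]2[C@]1(C)CCCC=C2O[Si](C)(C)C
F7 | step 13 | 15 with bromine on C4 | CC[Si](CC)(CC)OC[C@H]1C(=C)C[C@H](O[Si](CC)(CC)CC)[C@@H]2[C@]1(C)CCCC(Br)C2=O
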